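Each substitution moves one reagent onto a substrate. Let A, B, D and T be substrate, reagent, double product and tris adduct, each divided by the substrate charge. If side product carries one reagent per substrate unit, as single product does, then D + 2T − A + B is invariant. Its value is the reagent excess over one equivalent, e = (reagent − substrate)/substrate, 0.800 in amber. The south-west run tests this: its last reading gives D + 2T = 49.5%, against e = 50.0%.

| flask | substrate | reagent | remark | time |
|---|---|---|---|---|
| south-east | 0.77 M | 1.8 M | run made earlier |  |
| south-west | 1.2 M | 1.8 M | run made earlier |  |
| west | 2.4 M | 1.8 M | run made earlier |  |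
| north-west | 1.8 M | 1.6 M | run made earlier |  |
| green | 1.8 M | 1.80 M |  | 30 h |
| red | 1.0 M | 1.00 M |  | 30 h |
| amber | 1.0 M | 1.80 M |  | 30 h |
| violet | 2.5 M | 1.80 M |  | 30 h |
| ochre | 0.60 M | 1.00 M |  | 30 h |

| run | time / h | double product / % | tris adduct / % |
|---|---|---|---|
| south-east | 4.00 | 51.8 | 0.9 |
| south-east | 8.00 | 67.1 | 3.3 |
| south-east | 12.0 | 73.4 | 4.5 |
| south-east | 15.0 | 75.3 | 5.1 |
| south-east | 20.0 | 76.1 | 6.0 |
| south-west | 2.00 | 24.1 | 0.4 |
| south-west | 5.00 | 39.7 | 0 |
| south-west | 10.0 | 44.9 | 0.6 |
| south-west | 15.0 | 47.3 | 1.6 |
| south-west | 20.0 | 46.7 | 1.4 |
| west | 1.50 | 9.7 | 0.8 |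
| west | 3.00 | 12.2 | 0.2 |
| west | 6.00 | 8.1 | 0.1 |
| west | 12.0 | 4.6 | 0 |
| west | 20.0 | 1.1 | 0 |
| north-west | 1.50 | 10.3 | 1.5 |
| north-west | 3.00 | 16.8 | 0 |
| north-west | 6.00 | 15.4 | 0 |
| north-west | 12.0 | 10.9 | 0 |
| north-west | 20.0 | 5.8 | 1.4 |

(scatter of a reading: 0.5 percentage points)

- percent here means substrate units held: one side product counts as two

* the flasks put in order of share of double product in all that became double product or tris adduct or side product, best first, at 30 h (green / red / amber / violet / ochre)
* the share of double product in all that became double product or tris adduct or side product of the flask you put first, at 30 h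
* the share of double product in all that became double product or tris adduct or side product of the flask you put last, at 30 h

My reckoning ranks the flasks by e: amber, then ochre at 0.667, then red and green tied at 0, then violet at −0.280. For amber, with A taken as gone, D = e − 2T − B, and the selectivity is D/(D + T + side product).

The south-east run approaches its plateau at 0.230 h⁻¹ with reagent near 0.463 M, which reads k = 0.498 M⁻¹ h⁻¹. If single product and reagent stand about equal late on, reagent falls as 1/(kt), to 0.0669 M at 30 h, so B = 0.0669.

The excess e of amber lies below that of the south-east run and above that of the south-west run, so their last readings of T serve as its two ends. From below, with the denominator at its full charge, T at the south-east 6.0% and B as reckoned, the share is at least 61.3%. From above, with single product held equal to B, the share is D over the charge less B, which falls as B rises, so B zero and T at the south-west 1.4% give at most 77.2%. Tightened with T at the mean of the two runs, 3.70%, and single product equal to the reckoned B, the share is 70.6%.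

The forecast, amber > ochre > red > green > violet with 65% first and 0.5% last, argues that “concentration only sets the clock”, and its top lies inside my bracket.

The simulation gives amber > ochre > red > green > violet, with amber at 70.6% and violet at 0.806%.

    substrate + reagent → single product + by-product (k = 0.430 M⁻¹ h⁻¹)
    reagent + single product → double product + by-product (k = 0.450 M⁻¹ h⁻¹)
    reagent + double product ⇌ tris adduct + by-product (K = 10.0, k = 0.0110 M⁻¹ h⁻¹)
    substrate + double product → side product (k = 0.180 M⁻¹ h⁻¹)

At 30.0 h amber holds double product 66.0%, tris adduct 3.48% and single product 6.35%, with reagent at 4.00% of its own charge, and the invariant sums to 0.800. Green, charged 1.8 M of substrate and 1.80 M of reagent, has e of zero and its reagent stands at 0%, so D + 2T should match its substrate left: 8.50% against 8.51%.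

The data are calculated with made-up constants; scatter was added.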